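**Retrosynthetic overview**
1. Endgame: maackiaflavanone A comes from its 5,2'-bis(silyl ether), which comes from a flavanone carrying an allyl ester on C3; the ester is lost by Tsuji–Trost deallylation and decarboxylation.
2. Key disconnection C3–C4 (ring C is formed last): enantioselective rhodium-catalysed intramolecular hydroacylation of an open, achiral aryl ether, in which the formyl carbon (future C4) adds to C3 and its hydrogen to C2 of an O1-bound C2=C3 double bond.
3. Enabling feature: C4 sits on C4a of ring A, ortho to C8a–O1, so cutting C3–C4 leaves a salicylaldehyde whose phenolic oxygen is O1. C3 is the methylene next to the ketone, so it can carry an ester that polarises C2=C3 and later leaves as CO2.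
4. O1–C2 disconnection: oxa-Michael addition of the ring A salicylaldehyde to a ring B/D aryl propiolate, whose C3 carbon comes from CBr4 in a Corey–Fuchs sequence.
5. Ring order: ring A is bought (phloroglucinaldehyde, then methylated, C-prenylated, mono-silylated); ring D is closed onto resorcinol (ring B); ring C is closed last.

Key step: step 10

Remark on the chemistry: the sense of induction of the chiral rhodium catalyst cannot be predicted with certainty; the ligand antipode that gives the (2S) product is to be used (both antipodes of DTBM-SEGPHOS being equally available).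

**Step 1**
Reactants: 1 2,4,6-trihydroxybenzaldehyde
Product: 2 2,6-dihydroxy-4-methoxybenzaldehyde
Conditions: MeI (1.0 equiv), K2CO3 (1.0 equiv), acetone, 0 °C to rt
Reagents that add atoms: iodomethane, CI
Why: Williamson etherification, in which the 4-hydroxyl is the most acidic and the only one not hydrogen-bonded to the formyl group, so one equivalent of base and MeI should alkylate it first.

**Step 2**
Reactants: 2 2,6-dihydroxy-4-methoxybenzaldehyde; 3 1-bromo-3-methylbut-2-ene (prenyl bromide)
Product: 4 2,6-dihydroxy-4-methoxy-3-(3-methylbut-2-en-1-yl)benzaldehyde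
Conditions: 10% aq. KOH, 0 °C to rt
Reagents that add atoms: none
Why: C-alkylation (C-prenylation) of the ambident phloroglucinol-type phenolate in water, where 2 is symmetrical so that C3 and C5 are equivalent and only one mono-C-prenyl isomer can form.

**Step 3**
Reactants: 4 2,6-dihydroxy-4-methoxy-3-(3-methylbut-2-en-1-yl)benzaldehyde
Product: 5 2-hydroxy-4-methoxy-3-(3-methylbut-2-en-1-yl)-6-[(triisopropylsilyl)oxy]benzaldehyde
Conditions: i-Pr3SiCl (1.05 equiv), imidazole, CH2Cl2, 0 °C
Reagents that add atoms: chlorotri(propan-2-yl)silane, CC(C)[Si](Cl)(C(C)C)C(C)C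
Why: Silyl ether formation under steric control, in which the bulky chloride should take the hydroxyl flanked by H rather than the one flanked by the prenyl group, leaving free the phenol that becomes O1.

**Step 4**
Reactants: 6 resorcinol (used in excess); 7 3-methylbut-2-enal
Product: 8 2,2-dimethyl-2H-chromen-7-ol
Conditions: pyridine, 140 °C, sealed tube
Reagents that add atoms: none
Why: Chromene annulation, in which aldol-type C-alkylation para to one hydroxyl, dehydration to an ortho-quinone methide and oxa-6π electrocyclization close ring D.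

**Step 5**
Reactants: 8 2,2-dimethyl-2H-chromen-7-ol
Product: 9 7-hydroxy-2,2-dimethyl-2H-chromene-6-carbaldehyde
Conditions: MgCl2, Et3N, paraformaldehyde, MeCN, reflux
Reagents that add atoms: formaldehyde (used as paraformaldehyde), C=O
Why: Magnesium phenoxide-directed ortho-formylation, which should go to the less hindered ortho position C6 rather than to C8 between the two oxygens.

**Step 6**
Reactants: 9 7-hydroxy-2,2-dimethyl-2H-chromene-6-carbaldehyde
Product: 10 2,2-dimethyl-7-[(triisopropylsilyl)oxy]-2H-chromene-6-carbaldehyde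
Conditions: i-Pr3SiCl, imidazole, DMF, rt
Reagents that add atoms: chlorotri(propan-2-yl)silane, CC(C)[Si](Cl)(C(C)C)C(C)C
Why: Silyl ether formation protects the future 2'-hydroxyl for the organolithium and base steps that follow.

**Step 7**
Reactants: 10 2,2-dimethyl-7-[(triisopropylsilyl)oxy]-2H-chromene-6-carbaldehyde
Product: 11 6-(2,2-dibromoethenyl)-2,2-dimethyl-7-[(triisopropylsilyl)oxy]-2H-chromene
Conditions: CBr4, PPh3, CH2Cl2, 0 °C
Reagents that add atoms: tetrabromomethane, BrC(Br)(Br)Br
Why: First stage of the Corey–Fuchs reaction, a Wittig-type olefination with the dibromomethylene ylide that adds the carbon destined to be C3.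

**Step 8**
Reactants: 11 6-(2,2-dibromoethenyl)-2,2-dimethyl-7-[(triisopropylsilyl)oxy]-2H-chromene
Product: 13 prop-2-en-1-yl 3-{2,2-dimethyl-7-[(triisopropylsilyl)oxy]-2H-chromen-6-yl}prop-2-ynoate, via lithium acetylide 12 (not isolated)
Conditions: n-BuLi (2.1 equiv), THF, −78 °C; then ClCO2CH2CH=CH2, −78 to 0 °C
Reagents that add atoms: prop-2-en-1-yl carbonochloridate (allyl chloroformate), C=CCOC(=O)Cl; n-butyllithium, [Li]CCCC (supplies only the lithium of 12)
Why: Second stage of the Corey–Fuchs reaction, in which bromine–lithium exchange, 1,2-shift to the alkyne and deprotonation give the acetylide, which the chloroformate acylates.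

**Step 9**
Reactants: 5 2-hydroxy-4-methoxy-3-(3-methylbut-2-en-1-yl)-6-[(triisopropylsilyl)oxy]benzaldehyde; 13 prop-2-en-1-yl 3-{2,2-dimethyl-7-[(triisopropylsilyl)oxy]-2H-chromen-6-yl}prop-2-ynoate
Product: 14 prop-2-en-1-yl (2Z)-3-{2,2-dimethyl-7-[(triisopropylsilyl)oxy]-2H-chromen-6-yl}-3-{2-formyl-5-methoxy-6-(3-methylbut-2-en-1-yl)-3-[(triisopropylsilyl)oxy]phenoxy}prop-2-enoate
Conditions: Cs2CO3 (0.2 equiv), MeCN, 40 °C; chromatography to a single alkene isomer
Reagents that add atoms: none
Why: Oxa-Michael addition of the phenoxide to the β-carbon of the aryl propiolate forms the O1–C2 bond, the free phenol present under catalytic base should protonate the vinyl anion, and anti addition should favour the Z isomer.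

**Step 10**
Reactants: 14 prop-2-en-1-yl (2Z)-3-aryl-3-(2-formylaryloxy)prop-2-enoate as named in step 9
Product: 15 prop-2-en-1-yl (2S,3RS)-2-{2,2-dimethyl-7-[(triisopropylsilyl)oxy]-2H-chromen-6-yl}-7-methoxy-8-(3-methylbut-2-en-1-yl)-4-oxo-5-[(triisopropylsilyl)oxy]-3,4-dihydro-2H-chromene-3-carboxylate
Conditions: [Rh(nbd)2]BF4 (5 mol %), DTBM-SEGPHOS (5.5 mol %, the antipode that gives 15), activated with H2 and degassed; acetone, 40 °C, Ar
Reagents that add atoms: none
Why: Proposed new method: the cationic monovalent rhodium bisphosphine complex should insert into the formyl C–H bond of 14 with help from the neighbouring O1 ether oxygen, the trivalent rhodium acyl hydride should deliver hydride to the oxygenated β-carbon C2 so that rhodium sits on C3 as a C-bound ester enolate, and C–C reductive elimination should join C3 to the acyl carbon C4. The closest known reaction type is the enantioselective rhodium-catalysed intramolecular alkene hydroacylation of 2-(alkenyloxy)benzaldehydes and of trisubstituted alkenes to chroman-4-ones and related benzo-fused ketones, in which β-aryloxy alkylrhodium intermediates of the same kind go on to product; a β-aryloxy acrylate has not been used as the alkene. Ring C is closed in the 6-endo-trig mode, both alkene carbons ending up in the ring. The C2 stereocenter is set by the chiral bisphosphine, which selects the alkene face for hydride delivery, while C3 arises by syn addition as a configurationally labile β-keto ester centre that is erased in step 11. The step needs 6-endo over 5-exo closure and reductive elimination over decarbonylation: the 5-exo path would put rhodium on the fully substituted C2, hydride transfer to the β-carbon of an acrylate is the polarity-matched direction, and the two ortho substituents of the aldehyde together with O1 chelation should hold the acyl rhodium species against loss of CO. The single Z geometry of 14 secures one family of diastereomeric transition states and the non-basic medium keeps the product from retro-oxa-Michael opening.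

**Step 11**
Reactants: 15 allyl (2S,3RS)-4-oxoflavanone-3-carboxylate as named in step 10
Product: 17 (2S)-2-{2,2-dimethyl-7-[(triisopropylsilyl)oxy]-2H-chromen-6-yl}-7-methoxy-8-(3-methylbut-2-en-1-yl)-5-[(triisopropylsilyl)oxy]-2,3-dihydro-4H-chromen-4-one, via β-keto acid 16 (not isolated)
Conditions: Pd(PPh3)4 (5 mol %), dimedone (1.5 equiv), THF, rt then 45 °C
Reagents that add atoms: none
Why: Tsuji–Trost deallylation (allyl transfer from the π-allyl complex of divalent palladium to dimedone) should free the β-keto acid, which loses CO2 on gentle warming under neutral conditions that avoid enolate formation, so C2 is untouched.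

**Step 12**
Reactants: 17 (2S)-bis(triisopropylsilyl) flavanone as named in step 11
Product: 18 maackiaflavanone A, (2S)-5-hydroxy-2-(7-hydroxy-2,2-dimethyl-2H-chromen-6-yl)-7-methoxy-8-(3-methylbut-2-en-1-yl)-2,3-dihydro-4H-chromen-4-one
Conditions: Bu4NF (2.4 equiv), AcOH (2.4 equiv), THF, 0 °C
Reagents that add atoms: none
Why: Fluoride-induced cleavage of both aryl silyl ethers, with acetic acid buffering to keep the medium non-basic so that the flavanone should not open to the chalcone and C2 should keep its configuration.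

**Compound list**
1 | 2,4,6-trihydroxybenzaldehyde | O=Cc1c(O)cc(O)cc1O | starting material
2 | 2,6-dihydroxy-4-methoxybenzaldehyde | COc1cc(O)c(C=O)c(O)c1 | intermediate
3 | 1-bromo-3-methylbut-2-ene | CC(C)=CCBr | starting material
4 | 2,6-dihydroxy-4-methoxy-3-(3-methylbut-2-en-1-yl)benzaldehyde | COc1cc(O)c(C=O)c(O)c1CC=C(C)C | intermediate
5 | 2-hydroxy-4-methoxy-3-(3-methylbut-2-en-1-yl)-6-[(triisopropylsilyl)oxy]benzaldehyde | COc1cc(O[Si](C(C)C)(C(C)C)C(C)C)c(C=O)c(O)c1CC=C(C)C | intermediate
6 | resorcinol | Oc1cccc(O)c1 | starting material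
7 | 3-methylbut-2-enal | CC(C)=CC=O | starting material
8 | 2,2-dimethyl-2H-chromen-7-ol | CC1(C)C=Cc2ccc(O)cc2O1 | intermediate
9 | 7-hydroxy-2,2-dimethyl-2H-chromene-6-carbaldehyde | CC1(C)C=Cc2cc(C=O)c(O)cc2O1 | intermediate
10 | 2,2-dimethyl-7-[(triisopropylsilyl)oxy]-2H-chromene-6-carbaldehyde | CC1(C)C=Cc2cc(C=O)c(O[Si](C(C)C)(C(C)C)C(C)C)cc2O1 | intermediate
11 | 6-(2,2-dibromoethenyl)-2,2-dimethyl-7-[(triisopropylsilyl)oxy]-2H-chromene | CC1(C)C=Cc2cc(C=C(Br)Br)c(O[Si](C(C)C)(C(C)C)C(C)C)cc2O1 | intermediate
12 | lithium {2,2-dimethyl-7-[(triisopropylsilyl)oxy]-2H-chromen-6-yl}ethynide (formed in the flask) | [Li]C#Cc1cc2C=CC(C)(C)Oc2cc1O[Si](C(C)C)(C(C)C)C(C)C | intermediate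
13 | prop-2-en-1-yl 3-{2,2-dimethyl-7-[(triisopropylsilyl)oxy]-2H-chromen-6-yl}prop-2-ynoate | C=CCOC(=O)C#Cc1cc2C=CC(C)(C)Oc2cc1O[Si](C(C)C)(C(C)C)C(C)C | intermediate
14 | prop-2-en-1-yl (2Z)-3-{2,2-dimethyl-7-[(triisopropylsilyl)oxy]-2H-chromen-6-yl}-3-{2-formyl-5-methoxy-6-(3-methylbut-2-en-1-yl)-3-[(triisopropylsilyl)oxy]phenoxy}prop-2-enoate | C=CCOC(=O)/C=C(\Oc1c(C=O)c(O[Si](C(C)C)(C(C)C)C(C)C)cc(OC)c1CC=C(C)C)c1cc2C=CC(C)(C)Oc2cc1O[Si](C(C)C)(C(C)C)C(C)C | intermediate
15 | prop-2-en-1-yl (2S,3RS)-2-{2,2-dimethyl-7-[(triisopropylsilyl)oxy]-2H-chromen-6-yl}-7-methoxy-8-(3-methylbut-2-en-1-yl)-4-oxo-5-[(triisopropylsilyl)oxy]-3,4-dihydro-2H-chromene-3-carboxylate (C2 defined; C3 labile, both epimers are used) | COc1cc(O[Si](C(C)C)(C(C)C)C(C)C)c2c(c1CC=C(C)C)O[C@H](c1cc3c(cc1O[Si](C(C)C)(C(C)C)C(C)C)OC(C)(C)C=C3)C(C(=O)OCC=C)C2=O | intermediate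
16 | (2S,3RS)-2-{2,2-dimethyl-7-[(triisopropylsilyl)oxy]-2H-chromen-6-yl}-7-methoxy-8-(3-methylbut-2-en-1-yl)-4-oxo-5-[(triisopropylsilyl)oxy]-3,4-dihydro-2H-chromene-3-carboxylic acid (formed in the flask) | COc1cc(O[Si](C(C)C)(C(C)C)C(C)C)c2c(c1CC=C(C)C)O[C@H](c1cc3c(cc1O[Si](C(C)C)(C(C)C)C(C)C)OC(C)(C)C=C3)C(C(=O)O)C2=O | intermediate
17 | (2S)-2-{2,2-dimethyl-7-[(triisopropylsilyl)oxy]-2H-chromen-6-yl}-7-methoxy-8-(3-methylbut-2-en-1-yl)-5-[(triisopropylsilyl)oxy]-2,3-dihydro-4H-chromen-4-one | COc1cc(O[Si](C(C)C)(C(C)C)C(C)C)c2c(c1CC=C(C)C)O[C@H](c1cc3c(cc1O[Si](C(C)C)(C(C)C)C(C)C)OC(C)(C)C=C3)CC2=O | intermediate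
18 | maackiaflavanone A, (2S)-5-hydroxy-2-(7-hydroxy-2,2-dimethyl-2H-chromen-6-yl)-7-methoxy-8-(3-methylbut-2-en-1-yl)-2,3-dihydro-4H-chromen-4-one | COc1cc(O)c2c(c1CC=C(C)C)O[C@H](c1cc3c(cc1O)OC(C)(C)C=C3)CC2=O | target

**Step count and risks**
Total steps: 12. Longest linear sequence: 9 steps (resorcinol 6 to 18 through steps 4 to 12).

Steps most likely to fail:

1. Step 10 (proposed new method). The acyl rhodium hydride may lose CO, or the alkylrhodium intermediate may eliminate the aryloxide, faster than the C–C reductive elimination. Facial selectivity in the hydride transfer to the tetrasubstituted push-pull carbon may also be poor. Fallback, setting out from 5 and 13 and coming back at 15: with a full equivalent of Cs2CO3 in dry DMSO and no proton source, the phenoxide of 5 should add to 13 and the vinyl anion should be trapped by the neighbouring formyl group (tandem oxa-Michael/aldol, ring C again closed at C3–C4). This should give racemic prop-2-en-1-yl 2-{2,2-dimethyl-7-[(triisopropylsilyl)oxy]-2H-chromen-6-yl}-4-hydroxy-7-methoxy-8-(3-methylbut-2-en-1-yl)-5-[(triisopropylsilyl)oxy]-4H-chromene-3-carboxylate F1. Oxidation of the crude alcohol with MnO2 in CH2Cl2 should give the flavone ester prop-2-en-1-yl 2-{2,2-dimethyl-7-[(triisopropylsilyl)oxy]-2H-chromen-6-yl}-7-methoxy-8-(3-methylbut-2-en-1-yl)-4-oxo-5-[(triisopropylsilyl)oxy]-4H-chromene-3-carboxylate F2. An asymmetric 1,4-reduction with a chiral copper hydride catalyst (Cu(OAc)2, DTBM-SEGPHOS of the required handedness, (EtO)2MeSiH, toluene, 0 °C, quench with AcOH) should then set C2 and return to 15.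

2. Step 9. The vinyl anion may add to the formyl group before it is protonated, the hindered phenoxide may add slowly, and the alkene geometry may scramble under base. Fallback, setting out from 13 and coming back at 14: hydrochlorination of 13 (LiCl, AcOH, 70 °C) should give prop-2-en-1-yl (2Z)-3-chloro-3-{2,2-dimethyl-7-[(triisopropylsilyl)oxy]-2H-chromen-6-yl}prop-2-enoate F3. Addition–elimination of the phenoxide of 5 on this vinyl chloride (K2CO3, DMF, rt) passes through an ester enolate that expels chloride instead of a vinyl anion, and should give 14 with retention of the Z geometry.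

3. Step 2. O-alkylation and double alkylation may compete with mono-C-alkylation of the phenolate. Fallback, setting out from 2 and 3 and coming back at 4: mono-O-prenylation (K2CO3, 1 equiv, acetone, rt) should give 2-hydroxy-4-methoxy-6-[(3-methylbut-2-en-1-yl)oxy]benzaldehyde F4. A Claisen–Cope rearrangement catalysed by Eu(fod)3 (CHCl3, 60 °C) should then move the prenyl group to the ring carbon para to the ether oxygen, which in this symmetrical series is compound 4.

**Further compounds**
F1 | step 10 | prop-2-en-1-yl 2-{2,2-dimethyl-7-[(triisopropylsilyl)oxy]-2H-chromen-6-yl}-4-hydroxy-7-methoxy-8-(3-methylbut-2-en-1-yl)-5-[(triisopropylsilyl)oxy]-4H-chromene-3-carboxylate (racemic at C4) | COc1cc(O[Si](C(C)C)(C(C)C)C(C)C)c2c(c1CC=C(C)C)OC(c1cc3c(cc1O[Si](C(C)C)(C(C)C)C(C)C)OC(C)(C)C=C3)=C(C(=O)OCC=C)C2O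
F2 | step 10 | prop-2-en-1-yl 2-{2,2-dimethyl-7-[(triisopropylsilyl)oxy]-2H-chromen-6-yl}-7-methoxy-8-(3-methylbut-2-en-1-yl)-4-oxo-5-[(triisopropylsilyl)oxy]-4H-chromene-3-carboxylate | COc1cc(O[Si](C(C)C)(C(C)C)C(C)C)c2c(c1CC=C(C)C)OC(c1cc3c(cc1O[Si](C(C)C)(C(C)C)C(C)C)OC(C)(C)C=C3)=C(C(=O)OCC=C)C2=O
F3 | step 9 | prop-2-en-1-yl (2Z)-3-chloro-3-{2,2-dimethyl-7-[(triisopropylsilyl)oxy]-2H-chromen-6-yl}prop-2-enoate | C=CCOC(=O)/C=C(\Cl)c1cc2C=CC(C)(C)Oc2cc1O[Si](C(C)C)(C(C)C)C(C)C
F4 | step 2 | 2-hydroxy-4-methoxy-6-[(3-methylbut-2-en-1-yl)oxy]benzaldehyde | COc1cc(O)c(C=O)c(OCC=C(C)C)c1
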